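The route rests on cutting the two C1–O bonds of the terminal rings A and C back to C–H. In these rings C1 lies ortho to the C6 isovaleryl ketone and meta to the C3 and C5 oxygens. In the des-oxy trimer C1 holds the only aromatic hydrogen, and ring B has none. One ketone-directed palladium oxidation of hepta-acetate 10 therefore installs both oxygens at once. They are then the only free phenols, so methylation needs no choice among hydroxyls. Compound 10 is the peracetylated trimer of two 4-methylresorcinol-derived isovaleryl ketones and isovalerylphloroglucinol. Its two methylene bridges are laid through a Mannich base instead of a mixed formaldehyde condensation.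

Key step: step 6

**Remarks**
- Atom numbers for rings A and C: C1 (H up to 10, OMe in 14), C2 (CH3), C3 (O), C4 (bridge carbon), C5 (O), C6 (isovaleryl). Ring B is the central phloroglucinol.
- Assumption: the target (C39H50O12) has no stereocentre and is taken as freely rotating about both bridges, so no stereochemical control is needed.
- Acetates are kept as the phenol masks. They are small enough for seven flanked phenols, they deactivate the rings, and they all leave in one mild operation.

**Step 1**
Reactants: 1 4-methylresorcinol; 2 isovaleryl chloride
Product: 3 1-(2,4-dihydroxy-5-methylphenyl)-3-methylbutan-1-one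
Conditions: AlCl3 (3 equiv), ClCH2CH2Cl, 0 → 60 °C; ice, 2 M HCl
Reagents that add atoms: none
Why: Friedel–Crafts acylation, with Fries shift of any aryl ester formed first, should go to the open carbon para to one hydroxyl and ortho to the other (C6), since the carbon between the hydroxyls is more crowded and C1 is meta to both, and the aluminium chelate of the product blocks a second acylation.

**Step 2**
Reactants: 3 1-(2,4-dihydroxy-5-methylphenyl)-3-methylbutan-1-one; 4 formaldehyde
Product: 5 1-[3-(dimethylaminomethyl)-2,4-dihydroxy-5-methylphenyl]-3-methylbutan-1-one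
Conditions: 37% aq. HCHO (1.1 equiv), 40% aq. Me2NH (1.2 equiv), EtOH, 0 °C → rt
Reagents that add atoms: dimethylamine, CNC
Why: Phenolic Mannich reaction in which the iminium ion from 4 and dimethylamine attacks C4, the only ring carbon still activated by both hydroxyls, as resacetophenones are known to do, while the free-amine medium keeps the ketone alpha-carbon out of play.

**Step 3**
Reactants: 6 phloroglucinol; 2 isovaleryl chloride
Product: 7 1-(2,4,6-trihydroxyphenyl)-3-methylbutan-1-one (isovalerylphloroglucinol)
Conditions: AlCl3 (4 equiv), CH2Cl2/MeNO2, 0 → 45 °C; ice, 2 M HCl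
Reagents that add atoms: none
Why: Friedel–Crafts acylation of the threefold-symmetric triol can give only one C-acyl product, and the deactivating, aluminium-bound first acyl group should hold the reaction at mono-acylation when one equivalent of 2 is used.

**Step 4**
Reactants: 5 Mannich base (2.2 equiv); 7 isovalerylphloroglucinol
Product: 9 1-[3,5-bis[[2,6-dihydroxy-3-methyl-5-(3-methylbutanoyl)phenyl]methyl]-2,4,6-trihydroxyphenyl]-3-methylbutan-1-one (des-oxy trimer), via ortho-quinone methide 8 (not isolated)
Conditions: 1,4-dioxane, 100 °C, slow N2 sweep, 5 added in portions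
Reagents that add atoms: none
Why: Loss of dimethylamine from the ortho-hydroxybenzylamine gives ortho-quinone methide 8, which the much more nucleophilic acylphloroglucinol 7 should trap by Michael-type C-alkylation at each of its two free ring carbons, and because the electrophilic carbon is only ever attached to rings A and C, which have no activated free position, the B–CH2–B and A–CH2–A products of a mixed formaldehyde condensation are designed out.

**Step 5**
Reactants: 9 des-oxy trimer
Product: 10 hepta-acetate of the des-oxy trimer (all seven phenols as OAc, C1–H on rings A and C)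
Conditions: Ac2O (excess), pyridine, DMAP (cat.), rt → 40 °C
Reagents that add atoms: acetic anhydride, CC(=O)OC(C)=O
Why: DMAP-catalysed O-acylation through the N-acetylpyridinium ion is strong enough for hydrogen-bonded and doubly flanked phenols, and the seven acetates lock the bridges against retro-Michael exchange, lower the electron density of all three rings and release the ketone oxygens from hydrogen bonds for step 6.

**Step 6**
Reactants: 10 hepta-acetate of the des-oxy trimer
Product: 12 hepta-acetate bearing a free hydroxyl at C1 of ring A and of ring C, via bis(trifluoroacetate) 11 (not isolated)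
Conditions: Pd(OCOCF3)2 (20 mol %), PhI(OCOCF3)2 (4 equiv), dry ClCH2CH2Cl, 80 °C; then THF/H2O, rt
Reagents that add atoms: bis(trifluoroacetoxy)iodobenzene, O=C(OI(OC(=O)C(F)(F)F)c1ccccc1)C(F)(F)F
Why: Each terminal ketone oxygen binds divalent palladium and brings it to the adjacent C1–H, which is cleaved by concerted metalation–deprotonation to a five-membered palladacycle; the trivalent-iodine oxidant raises this to tetravalent palladium, and C–O reductive elimination gives aryl trifluoroacetate 11, which water cleaves to phenol 12. The closest known reaction type is the ketone-directed ortho C–H hydroxylation of alkyl aryl ketones with palladium carboxylates and a hypervalent iodine or persulfate oxidant, run here twice in one molecule. No ring is closed and no stereocentre is made. The two C1–H bonds are the only aromatic C–H bonds of 10 and the ring B ketone has both ortho carbons filled, so the site on the arenes is fixed by the substrate; C1 is also ortho to the methyl and para to the bridge carbon, while both acetoxy groups sit meta to it. The selectivity needed is for this C(sp2)–H over the benzylic CH2 and CH3, the alpha-keto CH2 and the tertiary C–H bonds, and it should come from chelation, from the seven ring-deactivating acetates, and from a two-electron oxidant in a non-acidic solvent in place of a radical-forming persulfate in neat acid. Until work-up the new oxygens stay masked as trifluoroacetates, which guards them against over-oxidation.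

**Step 7**
Reactants: 12 dihydroxy hepta-acetate
Product: 13 hepta-acetate bearing OMe at C1 of ring A and of ring C
Conditions: MeI (10 equiv), Ag2O (3 equiv), 4 Å molecular sieves, CH2Cl2, rt → 40 °C, dark
Reagents that add atoms: iodomethane, CI
Why: Purdie-type O-methylation with Ag2O and MeI, a standard answer to chelated phenols in base-sensitive substrates, touches only the two free C1 hydroxyls, and the absence of carbonate or alkoxide avoids acetate loss and the Baker–Venkataraman acyl shift that is open to ortho-acetoxy ketones with alpha-hydrogens.

**Step 8**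
Reactants: 13 dimethoxy hepta-acetate
Product: 14 target, 1-[3,5-bis[[2,6-dihydroxy-4-methoxy-3-methyl-5-(3-methylbutanoyl)phenyl]methyl]-2,4,6-trihydroxyphenyl]-3-methylbutan-1-one
Conditions: K2CO3 (8 equiv), degassed MeOH/THF, argon, 0 °C → rt; 1 M HCl to pH 3
Reagents that add atoms: none
Why: Carbonate-mediated transesterification (Zemplén-type methanolysis) removes aryl acetates far faster than it could touch aryl methyl ethers or ketones, and low temperature, exclusion of air and an early acid quench should keep the polyphenolate from oxidation and from retro-Michael exchange of its bridges.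

**Compound list**
1 | 4-methylresorcinol | Cc1ccc(O)cc1O | starting material
2 | isovaleryl chloride | CC(C)CC(Cl)=O | starting material
3 | 1-(2,4-dihydroxy-5-methylphenyl)-3-methylbutan-1-one | CC(C)CC(=O)c1cc(C)c(O)cc1O | intermediate
4 | formaldehyde | C=O | starting material
5 | 1-[3-(dimethylaminomethyl)-2,4-dihydroxy-5-methylphenyl]-3-methylbutan-1-one | CC(C)CC(=O)c1cc(C)c(O)c(CN(C)C)c1O | intermediate
6 | phloroglucinol | Oc1cc(O)cc(O)c1 | starting material
7 | 1-(2,4,6-trihydroxyphenyl)-3-methylbutan-1-one | CC(C)CC(=O)c1c(O)cc(O)cc1O | intermediate
8 | 5-hydroxy-2-methyl-6-methylidene-4-(3-methylbutanoyl)cyclohexa-2,4-dien-1-one (ortho-quinone methide, not isolated) | C=C1C(=O)C(C)=CC(C(=O)CC(C)C)=C1O | intermediate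
9 | des-oxy trimer, heptaphenol | CC(C)CC(=O)c1cc(C)c(O)c(Cc2c(O)c(Cc3c(O)c(C)cc(C(=O)CC(C)C)c3O)c(O)c(C(=O)CC(C)C)c2O)c1O | intermediate
10 | hepta-acetate of the des-oxy trimer | CC(C)CC(=O)c1cc(C)c(OC(C)=O)c(Cc2c(OC(C)=O)c(Cc3c(OC(C)=O)c(C)cc(C(=O)CC(C)C)c3OC(C)=O)c(OC(C)=O)c(C(=O)CC(C)C)c2OC(C)=O)c1OC(C)=O | intermediate
11 | hepta-acetate C1,C1-bis(trifluoroacetate) (not isolated) | CC(C)CC(=O)c1c(OC(=O)C(F)(F)F)c(C)c(OC(C)=O)c(Cc2c(OC(C)=O)c(Cc3c(OC(C)=O)c(C)c(OC(=O)C(F)(F)F)c(C(=O)CC(C)C)c3OC(C)=O)c(OC(C)=O)c(C(=O)CC(C)C)c2OC(C)=O)c1OC(C)=O | intermediate
12 | hepta-acetate with two C1 hydroxyls | CC(C)CC(=O)c1c(O)c(C)c(OC(C)=O)c(Cc2c(OC(C)=O)c(Cc3c(OC(C)=O)c(C)c(O)c(C(=O)CC(C)C)c3OC(C)=O)c(OC(C)=O)c(C(=O)CC(C)C)c2OC(C)=O)c1OC(C)=O | intermediate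
13 | hepta-acetate with two C1 methoxyls | CC(C)CC(=O)c1c(OC)c(C)c(OC(C)=O)c(Cc2c(OC(C)=O)c(Cc3c(OC(C)=O)c(C)c(OC)c(C(=O)CC(C)C)c3OC(C)=O)c(OC(C)=O)c(C(=O)CC(C)C)c2OC(C)=O)c1OC(C)=O | intermediate
14 | CNP0158539.0 | COc1c(C)c(O)c(Cc2c(O)c(Cc3c(O)c(C)c(OC)c(C(=O)CC(C)C)c3O)c(O)c(C(=O)CC(C)C)c2O)c(O)c1C(=O)CC(C)C | target

**Step count**
Total step count: 8.
Longest linear sequence: 7 (steps 1, 2, 4, 5, 6, 7, 8). Step 3 is the side branch.

**Steps most likely to fail**

1. **Step 6.**
 - Risk: palladation may stall, because C1–H is wedged between the C2 methyl and a ketone that the C5 acetate twists out of the ring plane. Long heating with the oxidant then invites benzylic or alpha-keto oxidation, acetate loss and one-sided conversion.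
 - Fallback: a route without C–H activation that sets out from 2, uses 4 and 7 on the way, and comes back at 14. Bought 2-methylphloroglucinol F1 is acylated with 2 (AlCl3) to 1-(2,4,6-trihydroxy-3-methylphenyl)-3-methylbutan-1-one F2, the only possible C-acyl isomer. MOMCl/iPr2NEt caps the unchelated hydroxyl and the less hindered chelated one to give the bis-MOM ether F3, whose only free phenol lies between methyl and ketone. MeI/K2CO3 gives the methyl ether F4. HCl in MeOH frees 1-(4,6-dihydroxy-2-methoxy-3-methylphenyl)-3-methylbutan-1-one F5. A Mannich reaction with 4 and dimethylamine gives the benzylamine F6, and two equivalents of it alkylate 7 as in step 4 to give 14 directly.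

2. **Step 4.**
 - Risk: the quinone methide may be used up by ipso attack on unreacted 5, the second alkylation of ring B may lag, and the liberated amine may start exchange of bridges at 100 °C.
 - Fallback: the roles of the partners are reversed, setting out from 7 and 3 and coming back at 9. Compound 7 is aminomethylated twice with 4 and dimethylamine to 1-[3,5-bis(dimethylaminomethyl)-2,4,6-trihydroxyphenyl]-3-methylbutan-1-one F7, in which ring B has no free carbon left. This is heated with an excess of recoverable 3, whose C4 then serves as the nucleophile.

3. **Step 7.**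
 - Risk: methylation of a hydrogen-bonded phenol flanked on both sides may be slow, which gives time for intermolecular acetyl transfer onto the new hydroxyls.
 - Fallback: from 12 back to 13 by Mitsunobu etherification (MeOH, PPh3, DIAD, THF, 0 °C → rt). This activates methanol as its alkoxyphosphonium ion and asks of the phenol only acidity, under neutral and metal-free conditions. This detour makes no new compound (F0).

**Further compounds**
F1 | step 6 | 2-methylphloroglucinol (bought) | Cc1c(O)cc(O)cc1O
F2 | step 6 | 1-(2,4,6-trihydroxy-3-methylphenyl)-3-methylbutan-1-one | CC(C)CC(=O)c1c(O)cc(O)c(C)c1O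
F3 | step 6 | 1-[2-hydroxy-4,6-bis(methoxymethoxy)-3-methylphenyl]-3-methylbutan-1-one | CC(C)CC(=O)c1c(OCOC)cc(OCOC)c(C)c1O
F4 | step 6 | 1-[2-methoxy-4,6-bis(methoxymethoxy)-3-methylphenyl]-3-methylbutan-1-one | CC(C)CC(=O)c1c(OCOC)cc(OCOC)c(C)c1OC
F5 | step 6 | 1-(4,6-dihydroxy-2-methoxy-3-methylphenyl)-3-methylbutan-1-one | CC(C)CC(=O)c1c(O)cc(O)c(C)c1OC
F6 | step 6 | 1-[5-(dimethylaminomethyl)-4,6-dihydroxy-2-methoxy-3-methylphenyl]-3-methylbutan-1-one | CC(C)CC(=O)c1c(O)c(CN(C)C)c(O)c(C)c1OC
F7 | step 4 | 1-[3,5-bis(dimethylaminomethyl)-2,4,6-trihydroxyphenyl]-3-methylbutan-1-one | CC(C)CC(=O)c1c(O)c(CN(C)C)c(O)c(CN(C)C)c1O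
F0 | step 7 | none | none
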